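All constants stand for no real mixture; what happens was integrated by code.

Into a closed, stirred vessel at constant temperature go starting material, coupling partner, a little catalyst and a trace of protic impurity, and the partner charge differs from flask to flask.

all flasks: starting material 20 mM; protic impurity 0.400 mM; free catalyst 0.44 mM; time 2.0 h

| charge | coupling partner |
|---|---|
| Sunday's | 22.0 mM |
| Friday's | 29.0 mM |
| Monday's | 37.0 mM |

    coupling partner + by-product ⇌ idle adduct, settled at all times (K1 = 13000 M⁻¹)
    starting material + protic impurity → quenched substrate (k2 = 16 M⁻¹ min⁻¹)
    starting material + catalyst intermediate B ⇌ catalyst intermediate C (K3 = 110 M⁻¹, k3 = 92 M⁻¹ min⁻¹)
    coupling partner + free catalyst → catalyst intermediate A (k4 = 85 M⁻¹ min⁻¹)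
    catalyst intermediate A → by-product + catalyst intermediate B (k5 = 2.0 min⁻¹)
    catalyst intermediate C → free catalyst + target (k6 = 1.9 min⁻¹)

- part of the starting material that has reacted at the end, Sunday's
- part of the starting material that has reacted at the end, Friday's
- part of the starting material that has reacted at the end, Monday's
- what raising the concentration of coupling partner from its lowest to its highest value here does to the part of the starting material that has reacted (changes below 5 percentage points count as none) (it rises / no change / it falls)

- amounts and yields of by-product count idle adduct too
- run time (Sunday's): 2.0 h

Read the scheme as a cycle: free catalyst takes up partner, sheds by-product, takes up starting material, releases target and returns. Each turn uses one partner, so the natural zero of the scale is a one-to-one charge. Sunday's flask, at 1.10 partner per starting material, clears that line, which promises full conversion.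

That count is too kind for a run of this length, because K1 times Sunday's partner charge is 290, so by-product is mostly held as idle adduct, and each turn costs two partners while that binding holds. The balance point is therefore two partners per starting material, and the richest flask here lies below it. Call X the partner budget: half the partner charge over the starting-material charge. Sunday's X is 55.0%, the share of starting material turned when, by this two-partner count, free partner reaches zero. Friday's is 72.5% and Monday's 92.5%.

Is the bend at X sharp, though, given that binding weakens as partner falls? By-product is half bound at a free partner of 0.0769 mM, far below the charge. At that level, step 4 takes a catalyst 153 min per pick-up, longer than the run. So I expect X to mark a sharp slowing within the run, not a wall.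

The impurity stands outside the budget. Its half-life at the charged starting material is 2.17 min, short against the run, so it adds 2.00% to each figure.

The last doubt is the clock. On Monday's flask, τ, the sum of the four waits at starting concentrations, is 1.89 min. That allows 28.0 mM of turnover against the 18.5 mM the budget counts. But τ is a starting value, and it stretches as both reactants fall, so I distrust that margin. I commit to 57.0% for Sunday's, 74.5% for Friday's, and something below 94.5% for Monday's.

The forecast gave 58%, 71% and 80%, with the trend it rises, reasoning that “free partner collapses once conversion reaches about half the partner loading”. Its Friday's figure is lower than mine, and for Monday's it names a number where I give an upper estimate for this run.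

The simulation gives it rises, by 22 percentage points, and the forecast's figures stand within tolerance.

| Flask | X plus impurity | Forecast | Reacted |
|---|---|---|---|
| Sunday's | 57.0% | 58% | 58.6% |
| Friday's | 74.5% | 71% | 71.9% |
| Monday's | 94.5% | 80% | 80.3% |

Monday's flask ends below its line with 15% of its partner still free, and at 2.00 h the half-life of partner by the step to catalyst intermediate A is 1.0 h, half the run. A neighbour flask, like Monday's but with 5.0 mM of starting material, has X of 370% and reaches 95.4%; at its 87.7% of target, two partners per target leave 76.3% of the charge, and it holds 74%.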